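**Plan**

1. Retrosynthesis: first the O7–MOM bond, then C4–C4a and O1–C8a of the pyranone together. This returns O1–C2–C3–C4(=O) as the (S)-4-aryl-oxetan-2-one 9 and ring A as the 2-fluoroaryllithium from 13. The lactone goes back through β-hydroxy acid and β-keto ester to methyl ketone 4; the prenyl–aryl bonds and the chromene ring are cut last.
2. Enabling feature: the pyranone contains the β-lactone sequence O1–C2(aryl)–C3H2–C4(=O). Its two other atoms, C4a and C8a, are adjacent arene carbons, and C8a is ortho to the C4 carbonyl. An arene C–C unit carrying Li (C4a) and F (C8a) can therefore be inserted into the lactone acyl–O bond.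
3. Forward order of rings: chromene of ring B (step 2), β-lactone (step 7), then expansion of the four-membered lactone to the six-membered pyranone on ring A (step 10). Both benzene rings are bought.
4. Stereochemistry: the only stereocenter (C2, S) is set by Ru/(S,S)-TsDPEN transfer hydrogenation of β-keto ester 5 (step 5). It is retained through lactonisation and ring expansion because the C2–O bond is never broken.
5. Helpers: F (leaving group) and Br/Li leave in step 10; MOM (directing and protecting group) leaves in step 11.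

Key step: step 10

Remark: locants O1, C2, C3, C4, C4a, C8, C8a and O7 are those of the 2,3-dihydro-4H-chromen-4-one core; "ArB" stands for the 2,2-dimethyl-8-(3-methylbut-2-en-1-yl)-2H-chromen-6-yl group.

**Route**

Step 1
Reactants: 1 1-(3-bromo-4-hydroxyphenyl)ethan-1-one
Product: 2 1-{3-bromo-4-[(2-methylbut-3-yn-2-yl)oxy]phenyl}ethan-1-one
Conditions: 3-chloro-3-methylbut-1-yne, K2CO3, KI (cat.), CuI (cat.), acetone, reflux
Reagents that add atoms: 3-chloro-3-methylbut-1-yne, CC(C)(Cl)C#C
Why: Copper-assisted Williamson-type O-alkylation of the phenoxide with the tertiary propargylic chloride (via the copper acetylide) should give the 1,1-dimethylpropargyl ether, the ketone being inert.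

Step 2
Reactants: 2 1-{3-bromo-4-[(2-methylbut-3-yn-2-yl)oxy]phenyl}ethan-1-one
Product: 3 1-(8-bromo-2,2-dimethyl-2H-chromen-6-yl)ethan-1-one
Conditions: N,N-diethylaniline, 190 °C
Reagents that add atoms: none
Why: Thermal aryl propargyl ether rearrangement, that is a propargyl Claisen [3,3] shift to the only free ortho carbon followed by tautomerisation, 1,5-H shift and oxa-6π electrocyclisation, should close the 2,2-dimethyl-2H-chromene ring while bromine blocks the other ortho position.

Step 3
Reactants: 3 1-(8-bromo-2,2-dimethyl-2H-chromen-6-yl)ethan-1-one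
Product: 4 1-[2,2-dimethyl-8-(3-methylbut-2-en-1-yl)-2H-chromen-6-yl]ethan-1-one
Conditions: Bu3SnCH2CH=CMe2, Pd(PPh3)4 (5 mol %), DMF, 100 °C
Reagents that add atoms: tributyl(3-methylbut-2-en-1-yl)stannane, CCCC[Sn](CCCC)(CCCC)CC=C(C)C
Why: Stille cross-coupling of the aryl bromide with the prenylstannane should install the linear prenyl group, since transfer through the less hindered α-carbon is preferred and ketone, chromene alkene and ether are inert to Pd(0).

Step 4
Reactants: 4 1-[2,2-dimethyl-8-(3-methylbut-2-en-1-yl)-2H-chromen-6-yl]ethan-1-one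
Product: 5 ethyl 3-(ArB)-3-oxopropanoate
Conditions: NaH, (EtO)2CO, THF, 65 °C; then AcOH, H2O
Reagents that add atoms: diethyl carbonate, CCOC(=O)OCC
Why: Crossed Claisen condensation of the ketone enolate with diethyl carbonate, pulled to completion by deprotonation of the β-keto ester, should give 5 without touching the alkenes.

Step 5
Reactants: 5 ethyl 3-(ArB)-3-oxopropanoate
Product: 6 ethyl (3S)-3-(ArB)-3-hydroxypropanoate
Conditions: RuCl[(S,S)-TsDPEN](p-cymene) (1 mol %), HCO2H/Et3N (5:2), DMF, 40 °C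
Reagents that add atoms: none
Why: Asymmetric transfer hydrogenation (Noyori type, outer-sphere Ru–H/N–H delivery): with the (S,S)-ligand the aryl group sits against the η6-arene (CH/π contact), so hydride adds to the Re face of the aryl ketone and sets the carbinol carbon as S, and the isolated and styrenic C=C bonds are not reduced by this catalyst.

Step 6
Reactants: 6 ethyl (3S)-3-(ArB)-3-hydroxypropanoate
Product: 7 (3S)-3-(ArB)-3-hydroxypropanoic acid
Conditions: LiOH·H2O, THF/H2O (3:1), 0 → 23 °C; then 1 M HCl to pH 4, 0 °C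
Reagents that add atoms: lithium hydroxide, [Li+].[OH-]
Why: Ester saponification (BAc2) at low temperature should give the β-hydroxy acid without retro-aldol cleavage or dehydration, and the stereocenter is not involved.

Step 7
Reactants: 7 (3S)-3-(ArB)-3-hydroxypropanoic acid
Product: 9 (4S)-4-(ArB)oxetan-2-one, via mixed sulfonic anhydride 8 (not isolated)
Conditions: PhSO2Cl (2 equiv), pyridine, 0 °C; used at once
Reagents that add atoms: none
Why: β-Lactonisation by carboxyl activation: the carboxylate is sulfonylated to mixed anhydride 8 and the free hydroxyl closes the ring by 4-exo-trig acyl substitution, so the C–O bond at the stereocenter stays intact (retention) and hydroxyl activation, which would trigger decarboxylative elimination, is avoided.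

Step 8
Reactants: 10 4-bromo-3-fluorophenol
Product: 11 1-bromo-2-fluoro-4-(methoxymethoxy)benzene
Conditions: NaH, MOMCl, DMF, 0 → 23 °C
Reagents that add atoms: chloromethyl methyl ether, COCCl
Why: Williamson etherification of the sodium phenoxide installs an acetal that directs the ortho-lithiation of step 9 and protects the later 7-OH against the organolithium chemistry.

Step 9
Reactants: 11 1-bromo-2-fluoro-4-(methoxymethoxy)benzene
Product: 13 1-bromo-2-fluoro-4-(methoxymethoxy)-3-(3-methylbut-2-en-1-yl)benzene, via aryllithium 12 (not isolated)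
Conditions: LDA, THF, −78 °C; then CuI (10 mol %), prenyl bromide, −78 → −40 °C
Reagents that add atoms: 1-bromo-3-methylbut-2-ene, CC(C)=CCBr
Why: Directed ortho-metalation with a lithium amide (deprotonation, no Br–Li exchange) removes the proton flanked by fluorine and OMOM, the most acidic one, and copper-catalysed SN2 allylation of aryllithium 12 with prenyl bromide below the onset of LiF elimination should give the linear prenyl arene.

Step 10
Reactants: 13 1-bromo-2-fluoro-4-(methoxymethoxy)-3-(3-methylbut-2-en-1-yl)benzene; 9 (4S)-4-(ArB)oxetan-2-one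
Product: 17 (2S)-2-(ArB)-7-(methoxymethoxy)-8-(3-methylbut-2-en-1-yl)-2,3-dihydro-4H-chromen-4-one, via aryllithium 14 (not isolated), via lithium oxetanolate 15 (not isolated), via lithium keto alkoxide 16 (not isolated)
Conditions: 13, n-BuLi (1.0 equiv), THF, −78 °C; cannulated into 9 (1.1 equiv), THF, −78 °C; then DMPU, −78 → 23 °C; aq. NH4Cl
Reagents that add atoms: none
Why: Proposed new method: Br–Li exchange gives the ortho-fluoroaryllithium 14, which adds to the strained acyl carbon of lactone 9 to give oxetanolate 15; this opens at the acyl–O bond to the benzylic lithium alkoxide 16, whose oxygen returns onto the fluorine-bearing arene carbon, so that C4a and C8a end up inserted between C4 and O1 of the former lactone (two-atom ring expansion, oxetan-2-one to chroman-4-one). The closest known reaction types are the acyl addition of organolithiums to β-lactones giving β-hydroxy ketones, the intramolecular SNAr etherification of ortho-fluoroaryl ketones, and the formally analogous insertion of arynes into the N–acyl bond of β-lactams. The pyranone ring closes by addition–elimination at C8a through a Meisenheimer complex stabilised by the ortho acyl group (6-endo-trig with respect to the C8a=C4a–C4=O unit), with Li+ assisting loss of fluoride. No stereocenter is formed: C2 comes from 9 with its S configuration, because acyl–O cleavage and aryl–O formation both leave the C2–O bond untouched. The step needs acyl attack instead of attack at the benzylic carbon or enolisation, single addition, and ring closure faster than retro-aldol cleavage or E1cB dehydration of 16. These are secured by the hard aryllithium at −78 °C on the strained carbonyl, by inverse addition of exactly one equivalent, and by the ortho-acyl activation of the only fluorine within six-membered reach; the base is consumed as the ring closes, so no base remains to open the flavanone.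

Step 11
Reactants: 17 (2S)-2-(ArB)-7-(methoxymethoxy)-8-(3-methylbut-2-en-1-yl)-2,3-dihydro-4H-chromen-4-one
Product: 18 (2S)-2-[2,2-dimethyl-8-(3-methylbut-2-en-1-yl)-2H-chromen-6-yl]-7-hydroxy-8-(3-methylbut-2-en-1-yl)-2,3-dihydro-4H-chromen-4-one
Conditions: 3 M HCl (aq), MeOH, 23–40 °C
Reagents that add atoms: none
Why: Acid-catalysed acetal cleavage (transacetalisation to dimethoxymethane) under dilute protic conditions should free the 7-OH, and C2 keeps its configuration because racemisation of flavanones runs through base-induced E1cB ring opening, not through acid.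

**Compound list**

1 | 1-(3-bromo-4-hydroxyphenyl)ethan-1-one | CC(=O)c1ccc(O)c(Br)c1 | starting material
2 | 1-{3-bromo-4-[(2-methylbut-3-yn-2-yl)oxy]phenyl}ethan-1-one | CC(=O)c1ccc(OC(C)(C)C#C)c(Br)c1 | intermediate
3 | 1-(8-bromo-2,2-dimethyl-2H-chromen-6-yl)ethan-1-one | CC(=O)c1cc(Br)c2OC(C)(C)C=Cc2c1 | intermediate
4 | 1-[2,2-dimethyl-8-(3-methylbut-2-en-1-yl)-2H-chromen-6-yl]ethan-1-one | CC(=O)c1cc(CC=C(C)C)c2OC(C)(C)C=Cc2c1 | intermediate
5 | ethyl 3-[2,2-dimethyl-8-(3-methylbut-2-en-1-yl)-2H-chromen-6-yl]-3-oxopropanoate | CCOC(=O)CC(=O)c1cc(CC=C(C)C)c2OC(C)(C)C=Cc2c1 | intermediate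
6 | ethyl (3S)-3-[2,2-dimethyl-8-(3-methylbut-2-en-1-yl)-2H-chromen-6-yl]-3-hydroxypropanoate | CCOC(=O)C[C@H](O)c1cc(CC=C(C)C)c2OC(C)(C)C=Cc2c1 | intermediate
7 | (3S)-3-[2,2-dimethyl-8-(3-methylbut-2-en-1-yl)-2H-chromen-6-yl]-3-hydroxypropanoic acid | OC(=O)C[C@H](O)c1cc(CC=C(C)C)c2OC(C)(C)C=Cc2c1 | intermediate
8 | benzenesulfonic (3S)-3-[2,2-dimethyl-8-(3-methylbut-2-en-1-yl)-2H-chromen-6-yl]-3-hydroxypropanoic anhydride | O=C(C[C@H](O)c1cc(CC=C(C)C)c2OC(C)(C)C=Cc2c1)OS(=O)(=O)c1ccccc1 | intermediate
9 | (4S)-4-[2,2-dimethyl-8-(3-methylbut-2-en-1-yl)-2H-chromen-6-yl]oxetan-2-one | O=C1C[C@@H](c2cc(CC=C(C)C)c3OC(C)(C)C=Cc3c2)O1 | intermediate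
10 | 4-bromo-3-fluorophenol | Oc1ccc(Br)c(F)c1 | starting material
11 | 1-bromo-2-fluoro-4-(methoxymethoxy)benzene | COCOc1ccc(Br)c(F)c1 | intermediate
12 | [3-bromo-2-fluoro-6-(methoxymethoxy)phenyl]lithium | COCOc1ccc(Br)c(F)c1[Li] | intermediate
13 | 1-bromo-2-fluoro-4-(methoxymethoxy)-3-(3-methylbut-2-en-1-yl)benzene | COCOc1ccc(Br)c(F)c1CC=C(C)C | intermediate
14 | [2-fluoro-4-(methoxymethoxy)-3-(3-methylbut-2-en-1-yl)phenyl]lithium | COCOc1ccc([Li])c(F)c1CC=C(C)C | intermediate
15 | lithium (4S)-4-[2,2-dimethyl-8-(3-methylbut-2-en-1-yl)-2H-chromen-6-yl]-2-[2-fluoro-4-(methoxymethoxy)-3-(3-methylbut-2-en-1-yl)phenyl]oxetan-2-olate (either configuration at C2 of the oxetane) | [Li]OC1(C[C@@H](c2cc(CC=C(C)C)c3OC(C)(C)C=Cc3c2)O1)c4ccc(OCOC)c(CC=C(C)C)c4F | intermediate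
16 | lithium (1S)-1-[2,2-dimethyl-8-(3-methylbut-2-en-1-yl)-2H-chromen-6-yl]-3-[2-fluoro-4-(methoxymethoxy)-3-(3-methylbut-2-en-1-yl)phenyl]-3-oxopropan-1-olate | CC(C)=CCc1c(OCOC)ccc(C(=O)C[C@H](O[Li])c2cc(CC=C(C)C)c3OC(C)(C)C=Cc3c2)c1F | intermediate
17 | (2S)-2-[2,2-dimethyl-8-(3-methylbut-2-en-1-yl)-2H-chromen-6-yl]-7-(methoxymethoxy)-8-(3-methylbut-2-en-1-yl)-2,3-dihydro-4H-chromen-4-one | CC(C)=CCc1cc([C@@H]2CC(=O)c3ccc(OCOC)c(CC=C(C)C)c3O2)cc2c1OC(C)(C)C=C2 | intermediate
18 | (2S)-2-[2,2-dimethyl-8-(3-methylbut-2-en-1-yl)-2H-chromen-6-yl]-7-hydroxy-8-(3-methylbut-2-en-1-yl)-2,3-dihydro-4H-chromen-4-one | CC(C)=CCc1cc([C@@H]2CC(=O)c3ccc(O)c(CC=C(C)C)c3O2)cc2c1OC(C)(C)C=C2 | target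

**Step count**

Total: 11 steps. Longest linear sequence: 9 steps (steps 1–7, 10, 11); the ring A branch (steps 8–9) joins in step 10.

**Steps most likely to fail**

Step 10 (Proposed new method). Double addition of the aryllithium, base-induced loss of the electron-rich lactone, or retro-aldol cleavage and dehydration of the lithium keto alkoxide may outrun the SNAr closure, costing yield and enantiomeric purity. The fallback uses known chemistry, sets out from 6 and 13, and comes back at 17. Hydroxy ester 6 is silylated (TBSCl, imidazole, DMF) to ethyl (3S)-3-{[tert-butyl(dimethyl)silyl]oxy}-3-(ArB)propanoate F1. MeNH(OMe)·HCl and i-PrMgCl (THF, −20 °C) convert it into the Weinreb amide (3S)-3-{[tert-butyl(dimethyl)silyl]oxy}-3-(ArB)-N-methoxy-N-methylpropanamide F2. Acylation of aryllithium 14 (from 13 and n-BuLi, −78 °C) with F2 gives (3S)-3-{[tert-butyl(dimethyl)silyl]oxy}-3-(ArB)-1-[2-fluoro-4-(methoxymethoxy)-3-(3-methylbut-2-en-1-yl)phenyl]propan-1-one F3; the chelated tetrahedral adduct excludes double addition and no free alkoxide is present. HF·pyridine (THF, 0 °C) gives the neutral hydroxy ketone (3S)-3-(ArB)-1-[2-fluoro-4-(methoxymethoxy)-3-(3-methylbut-2-en-1-yl)phenyl]-3-hydroxypropan-1-one F4. F4 is closed to 17 by base-mediated intramolecular SNAr (KHMDS, 18-crown-6, THF, −40 → 0 °C), under conditions tuned independently of the C–C bond formation.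

Step 7. Decarboxylative fragmentation of the electron-rich 4-aryl-β-lactone to the styrene, or ionisation at the benzylic C–O bond during electrophilic carboxyl activation, may destroy the lactone. The fallback sets out from 6 and comes back at 9. Ester 6 is converted with Me2AlSPh (AlMe3, PhSH, CH2Cl2, 0 °C) into S-phenyl (3S)-3-(ArB)-3-hydroxypropanethioate F5. The thioester is cyclised by thiophilic activation (AgOCOCF3, Na2HPO4, MeCN, 0 °C), so the lactone forms at low temperature without a sulfonyl chloride, pyridine or the free acid.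

Step 11. Acid-catalysed addition of the freed 7-OH to the neighbouring 8-prenyl group (chroman formation), or addition of methanol to the chromene, may compete with acetal cleavage. The fallback sets out from 13 and comes back at 18; the acid-labile acetal is exchanged for a fluoride-labile silyl ether before the fragments are joined. MOM is removed from 13 (2 M HCl, MeOH, 23 °C), where only a simple aryl bromide meets the acid, to give 4-bromo-3-fluoro-2-(3-methylbut-2-en-1-yl)phenol F6. TIPSCl and imidazole (DMF) give [4-bromo-3-fluoro-2-(3-methylbut-2-en-1-yl)phenoxy]tri(propan-2-yl)silane F7. Under the conditions of step 10 with 9, F7 reacts by way of [2-fluoro-3-(3-methylbut-2-en-1-yl)-4-{[tri(propan-2-yl)silyl]oxy}phenyl]lithium F8, the lithium oxetanolate F9 and the lithium keto alkoxide F10 to give (2S)-2-(ArB)-8-(3-methylbut-2-en-1-yl)-7-{[tri(propan-2-yl)silyl]oxy}-2,3-dihydro-4H-chromen-4-one F11. F11 is desilylated with TBAF buffered with AcOH (THF, 0 °C) to 18.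

**Further compounds**

F1 | step 10 | ethyl (3S)-3-{[tert-butyl(dimethyl)silyl]oxy}-3-[2,2-dimethyl-8-(3-methylbut-2-en-1-yl)-2H-chromen-6-yl]propanoate | CCOC(=O)C[C@H](O[Si](C)(C)C(C)(C)C)c1cc(CC=C(C)C)c2OC(C)(C)C=Cc2c1
F2 | step 10 | (3S)-3-{[tert-butyl(dimethyl)silyl]oxy}-3-[2,2-dimethyl-8-(3-methylbut-2-en-1-yl)-2H-chromen-6-yl]-N-methoxy-N-methylpropanamide | CON(C)C(=O)C[C@H](O[Si](C)(C)C(C)(C)C)c1cc(CC=C(C)C)c2OC(C)(C)C=Cc2c1
F3 | step 10 | (3S)-3-{[tert-butyl(dimethyl)silyl]oxy}-3-[2,2-dimethyl-8-(3-methylbut-2-en-1-yl)-2H-chromen-6-yl]-1-[2-fluoro-4-(methoxymethoxy)-3-(3-methylbut-2-en-1-yl)phenyl]propan-1-one | CC(C)=CCc1c(OCOC)ccc(C(=O)C[C@H](O[Si](C)(C)C(C)(C)C)c2cc(CC=C(C)C)c3OC(C)(C)C=Cc3c2)c1F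
F4 | step 10 | (3S)-3-[2,2-dimethyl-8-(3-methylbut-2-en-1-yl)-2H-chromen-6-yl]-1-[2-fluoro-4-(methoxymethoxy)-3-(3-methylbut-2-en-1-yl)phenyl]-3-hydroxypropan-1-one | CC(C)=CCc1c(OCOC)ccc(C(=O)C[C@H](O)c2cc(CC=C(C)C)c3OC(C)(C)C=Cc3c2)c1F
F5 | step 7 | S-phenyl (3S)-3-[2,2-dimethyl-8-(3-methylbut-2-en-1-yl)-2H-chromen-6-yl]-3-hydroxypropanethioate | O=C(C[C@H](O)c1cc(CC=C(C)C)c2OC(C)(C)C=Cc2c1)Sc1ccccc1
F6 | step 11 | 4-bromo-3-fluoro-2-(3-methylbut-2-en-1-yl)phenol | Oc1ccc(Br)c(F)c1CC=C(C)C
F7 | step 11 | [4-bromo-3-fluoro-2-(3-methylbut-2-en-1-yl)phenoxy]tri(propan-2-yl)silane | CC(C)[Si](Oc1ccc(Br)c(F)c1CC=C(C)C)(C(C)C)C(C)C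
F8 | step 11 | [2-fluoro-3-(3-methylbut-2-en-1-yl)-4-{[tri(propan-2-yl)silyl]oxy}phenyl]lithium | CC(C)=CCc1c(O[Si](C(C)C)(C(C)C)C(C)C)ccc([Li])c1F
F9 | step 11 | lithium (4S)-4-[2,2-dimethyl-8-(3-methylbut-2-en-1-yl)-2H-chromen-6-yl]-2-[2-fluoro-3-(3-methylbut-2-en-1-yl)-4-{[tri(propan-2-yl)silyl]oxy}phenyl]oxetan-2-olate | [Li]OC1(C[C@@H](c2cc(CC=C(C)C)c3OC(C)(C)C=Cc3c2)O1)c4ccc(O[Si](C(C)C)(C(C)C)C(C)C)c(CC=C(C)C)c4F
F10 | step 11 | lithium (1S)-1-[2,2-dimethyl-8-(3-methylbut-2-en-1-yl)-2H-chromen-6-yl]-3-[2-fluoro-3-(3-methylbut-2-en-1-yl)-4-{[tri(propan-2-yl)silyl]oxy}phenyl]-3-oxopropan-1-olate | CC(C)=CCc1c(O[Si](C(C)C)(C(C)C)C(C)C)ccc(C(=O)C[C@H](O[Li])c2cc(CC=C(C)C)c3OC(C)(C)C=Cc3c2)c1F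
F11 | step 11 | (2S)-2-[2,2-dimethyl-8-(3-methylbut-2-en-1-yl)-2H-chromen-6-yl]-8-(3-methylbut-2-en-1-yl)-7-{[tri(propan-2-yl)silyl]oxy}-2,3-dihydro-4H-chromen-4-one | CC(C)=CCc1cc([C@@H]2CC(=O)c3ccc(O[Si](C(C)C)(C(C)C)C(C)C)c(CC=C(C)C)c3O2)cc2c1OC(C)(C)C=C2
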